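The vessel was closed, stirred, of constant volume and isothermal, and the three new flasks differed in their charge of free base.

| flask | electrophile | nucleophile | free base | remark | time |
|---|---|---|---|---|---|
| blue | 0.25 M | 0.45 M | 0.14 M | run made earlier |  |
| teal | 0.25 M | 0.45 M | 0.31 M | run made earlier |  |
| Thursday's | 0.25 M | 0.450 M | 0.120 M |  | 80 min |
| Friday's | 0.25 M | 0.450 M | 0.160 M |  | 80 min |
| Wednesday's | 0.25 M | 0.450 M | 0.210 M |  | 80 min |

| run | time / min | electrophile / % | target / % |
|---|---|---|---|
| blue | 5.00 | 96.3 | 0.2 |
| blue | 8.00 | 97.8 | 3.1 |
| blue | 12.0 | 96.5 | 3.4 |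
| blue | 20.0 | 93.8 | 6.9 |
| blue | 30.0 | 91.5 | 8.9 |
| blue | 60.0 | 86.6 | 15.6 |
| teal | 10.0 | 97.2 | 3.4 |
| teal | 20.0 | 93.5 | 5.1 |
| teal | 30.0 | 91.6 | 9.4 |
| teal | 40.0 | 91.3 | 11.5 |
| teal | 50.0 | 86.6 | 13.2 |
| teal | 60.0 | 86.2 | 12.3 |

(standard deviation of a reading: 1 percentage point)

1. part of the electrophile that has reacted at the end, Thursday's
2. part of the electrophile that has reacted at the end, Friday's
3. part of the electrophile that has reacted at the end, Wednesday's
4. what raising the concentration of free base from its lowest to its highest value here does to the part of the electrophile that has reacted (changes below 5 percentage points count as none) (no change / it falls / it rises)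

- the numbers in the tables scatter with a standard deviation of 1 percentage point

In the blue run and the teal run free base stood at 0.14 M and 0.31 M, yet at 60.0 min the electrophile read 86.6% and 86.2%, against a scatter of 1 point. So I dropped free base from my reckoning and replaced the curved fall of the electrophile by one mean pseudo-first-order constant k′, taken from the mean of those readings:

k′ = 0.00244 min⁻¹

Dividing by c(nucleophile) gave the nucleophile constant, the mean rate constant per molar of nucleophile charged:

k′ / c(nucleophile) = 0.325 M⁻¹ h⁻¹

No run had varied the nucleophile, so its first order was my assumption. For each new flask after 80 min this gave: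

reacted = 17.7%

The reaction itself would use 9.84% of the nucleophile by then, so I estimated the error of holding c(nucleophile) at its charge at about 0.87 points. At the bench, 82.3% of the electrophile was still to be expected at the end of each new flask. The nucleophile charge and the time were not to be touched, as both stand in the exponent.

The forecast gave 18.5%, 18.5% and 18.5%, with no change, holding that “the rate looks zero order in base over this range”. My figure lay 0.80 points below it.

The flasks gave 18.5%, 18.5% and 18.5%, and no change, the change being 0.031 points.

    acid set free + free base ⇌ salt of the base (K = 2.00 × 10⁵ M⁻¹, k = 110 M⁻¹ h⁻¹)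
    nucleophile ⇌ dormant form (K = 0.290, k = 0.480 h⁻¹)
    nucleophile + acid set free ⇌ protonated nucleophile, settled at all times (K = 380 M⁻¹)
    electrophile + acid set free → side product (k = 3.30 M⁻¹ h⁻¹)
    electrophile + nucleophile → acid set free + target (k = 0.450 M⁻¹ h⁻¹)

Put on Thursday's, 0.325 M⁻¹ h⁻¹ gave 17.7% against 18.5%. At 80.0 min, the protonated nucleophile stood at 0.0419 M in Thursday's and 0.0396 M in Wednesday's, and the unbound nucleophile at 62% and 63% of its charge. The uptake of acid set free by free base made no difference to Wednesday's answer. In the neighbouring flask, Thursday's with 1.1 M of nucleophile, the same constant gave 37.9%, and that flask reached 39.5%, with 64% of its nucleophile still there, unbound.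

(The runs were computed for substances that don't exist; scatter was added.)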